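(The numbers in the tables are simulated with made-up constants; noise was put on by code.)

Slowness was not what I had to reckon with: the target in the grey run stood near its level at the first reading, 0.500 min, and the target in the red run at 30.0 s, both shorter times than the 4.0 min given to north and west. So I looked for a number that stays put.

common to all: starting material 0.068 M

| charge | reagent | second substrate | temperature | remark | time |
|---|---|---|---|---|---|
| grey | 0.022 M | 0.34 M | 65 °C | run made earlier |  |
| red | 0.052 M | 0.34 M | 76 °C | run made earlier |  |
| north | 0.0408 M | 0.340 M |  | at 80 °C until 2.0 min, from then on at 60 °C | 4.0 min |
| west | 0.0800 M | 0.340 M |  | at 80 °C throughout | 4.0 min |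

- grey (time / min: target / %, starting material / %): 0.500: 22.4, 76.4; 1.33: 25.8, 74.4; 3.00: 24.1, 75.3; 4.00: 24.4, 75.8
- red (time / s: target / %, starting material / %): 30.0: 47.4, 50.8; 60.0: 48.0, 49.4; 90.0: 45.9, 51.0; 120: 44.6, 52.2

(readings scatter by 0.5 percentage points)

1. which one finishes higher in amount of target, in percent of the starting material charged ("neither" within 2 percentage points) (north / west / neither)
2. amount of target at the end, in percent of the starting material charged, north
3. amount of target at the end, in percent of the starting material charged, west

I call the plateau quotient Q the target divided by the product of starting material and reagent not in target, each in M: an apparent equilibrium constant, read as thermodynamic rather than kinetic control. The mean of the grey readings gives 57.6 /M at 65 °C. The last red reading gives 39.4 /M at 76 °C, so the hotter run reads lower. Letting Q shrink by a constant factor per degree, I took 34.3 /M at 80 °C.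

The first setting is the reagent. If x is the target in M, and a and b are the charges of starting material and reagent, then Q = x/((a−x)(b−x)). At 80 °C this gives 36.0% with north's reagent and 58.2% with west's.

The second setting is temperature. North spends 2.00 min at 60 °C, longer than the grey run took to reach its level, so I let its quotient follow. The plateau quotient at the cold end is 68.4 /M, which in my reckoning puts north at 43.5%, still less than my figure for west.

The forecast also chose west, with 31% for north and 44% for west, holding that “the reagent is used up fast and part of it is wasted”; my figures are higher.

The flasks gave 38.5% in north and 51.1% in west, so west finished higher.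

    target ⇌ isomer of the product (K = 0.110, k = 0.00150 /s, Ea = 116 kJ/mol, ΔH = 2.00 kJ/mol)
    second substrate + reagent ⇌ second product (K = 5.40 /M, k = 0.0270 /M/s, Ea = 49.0 kJ/mol, ΔH = −24.0 kJ/mol)
    starting material + reagent ⇌ target (K = 69.0 /M, k = 1.70 /M/s, Ea = 40.0 kJ/mol, ΔH = −45.0 kJ/mol)
    (constants at 80 °C)

The way back from target to starting material and reagent is the main reason west ended where it did: west without that step ends at 88.7% against 51.1%. Kept at 68.4 /M, the quotient put north at 43.5% against its 38.5%, and at the end north held 0.00866 M of second product and 3.24% of isomer of the product, forms of the reagent that Q counts as free. The same quotient gives a neighbour of north, charged with 0.024 M of reagent, 27.2%, and that flask ended at 23.9%.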